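**Strategy.** Everything rests on disconnecting the C2–C3 bond of the 2,3-dihydrobenzofuran. C2 is benzylic to the guaiacyl ring and bonded to the ring oxygen O1, so it can start as the plain CH2 of an aryl benzyl ether, while C3 starts as the diazo carbon of an aryl diazoacetate on ring A (the benzo ring). A chiral dirhodium carbene at C3 inserts into one of the two enantiotopic C–H bonds of that CH2, closing the dihydrofuran ring and setting C2 in a single operation; C3 is then epimerised to trans. The ester becomes the CH2O arm, which is acylated with p-coumaric acid by a phenol-tolerant Mitsunobu reaction.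

Key step: step 6

Assumption: Rh2(S-PTTL)4 is taken to select the C–H bond that gives the 2R configuration, by analogy with closely related 2-(benzyloxy)phenyl diazoacetates; if the sense proves opposite, the mirror-image catalyst Rh2(R-PTTL)4 is used with no other change.

**Step 1**
Reactants: 1 dihydroconiferyl alcohol, 4-(3-hydroxypropyl)-2-methoxyphenol
Product: 2 4-(3-hydroxypropyl)-2-iodo-6-methoxyphenol
Conditions: I2, NaHCO3, THF/H2O, 0 °C to rt
Reagents that add atoms: iodine, II
Why: Electrophilic aromatic iodination of the phenol/phenoxide should go ortho to the hydroxyl group, because the para position carries the propyl chain and the other ortho position the methoxy group.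

**Step 2**
Reactants: 3 [4-(benzyloxy)-3-methoxyphenyl]methanol
Product: 4 1-(benzyloxy)-4-(chloromethyl)-2-methoxybenzene
Conditions: SOCl2, CH2Cl2, 0 °C to rt, used crude
Reagents that add atoms: thionyl chloride, O=S(Cl)Cl
Why: Deoxychlorination of an electron-rich benzylic alcohol through its chlorosulfite is fast and clean, and the benzyl aryl ether is inert.

**Step 3**
Reactants: 2 4-(3-hydroxypropyl)-2-iodo-6-methoxyphenol; 4 1-(benzyloxy)-4-(chloromethyl)-2-methoxybenzene
Product: 5 3-(4-{[4-(benzyloxy)-3-methoxybenzyl]oxy}-3-iodo-5-methoxyphenyl)propan-1-ol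
Conditions: K2CO3, Bu4NI (cat.), DMF, rt to 50 °C
Reagents that add atoms: none
Why: Williamson etherification in which K2CO3 deprotonates only the phenol (pKa about 10) and not the aliphatic alcohol, so the benzylic chloride should alkylate the phenoxide selectively.

**Step 4**
Reactants: 5 3-(4-{[4-(benzyloxy)-3-methoxybenzyl]oxy}-3-iodo-5-methoxyphenyl)propan-1-ol
Product: 6 tert-butyl[3-(4-{[4-(benzyloxy)-3-methoxybenzyl]oxy}-3-iodo-5-methoxyphenyl)propoxy]dimethylsilane
Conditions: TBSCl, imidazole, CH2Cl2, rt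
Reagents that add atoms: tert-butyldimethylsilyl chloride (TBSCl), CC(C)(C)[Si](C)(C)Cl
Why: Standard imidazole-mediated silylation of the only free hydroxyl group gives a silyl ether that survives the palladium, rhodium, ethoxide, hydride and hydrogenation steps and sets the propanol apart from the later C3 hydroxymethyl group.

**Step 5**
Reactants: 6 tert-butyl[3-(4-{[4-(benzyloxy)-3-methoxybenzyl]oxy}-3-iodo-5-methoxyphenyl)propoxy]dimethylsilane; 7 ethyl diazoacetate
Product: 8 ethyl 2-[2-{[4-(benzyloxy)-3-methoxybenzyl]oxy}-5-{3-[(tert-butyldimethylsilyl)oxy]propyl}-3-methoxyphenyl]-2-diazoacetate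
Conditions: Pd(PPh3)4 (5 mol %), Ag2CO3 (0.5 equiv), Et3N, toluene, rt, dark
Reagents that add atoms: none
Why: Palladium-catalysed cross-coupling of an aryl iodide with an acceptor diazo compound that keeps the diazo group, in which oxidative addition to zerovalent palladium, silver-assisted iodide abstraction, C-palladation of the deprotonated diazoacetate and reductive elimination should outrun loss of N2 at room temperature.

**Step 6**
Reactants: 8 ethyl 2-[2-{[4-(benzyloxy)-3-methoxybenzyl]oxy}-5-{3-[(tert-butyldimethylsilyl)oxy]propyl}-3-methoxyphenyl]-2-diazoacetate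
Product: 9 ethyl (2R,3S)-2-[4-(benzyloxy)-3-methoxyphenyl]-5-{3-[(tert-butyldimethylsilyl)oxy]propyl}-7-methoxy-2,3-dihydro-1-benzofuran-3-carboxylate (cis)
Conditions: Rh2(S-PTTL)4 [dirhodium tetrakis(N-phthaloyl-(S)-tert-leucinate)] (1 mol %), toluene, −60 °C, slow addition of 8
Reagents that add atoms: none
Why: Rh2(S-PTTL)4 expels N2 from 8 to give an electrophilic donor/acceptor rhodium carbene at the future C3, which inserts through a concerted, asynchronous, hydride-transfer-like three-centre transition state into one C–H bond of the ArO–CH2–Ar group, so that the C2–C3 bond and the C3–H bond form together. The closest known reaction type is the enantioselective intramolecular C–H insertion of 2-(benzyloxy)phenyl diazoacetates to cis-2-aryl-2,3-dihydrobenzofuran-3-carboxylates under catalysis by chiral dirhodium carboxylates (divalent rhodium). The dihydrofuran ring closes in the 1,5 mode (carbene carbon C3, then C3a, C7a, O1 and C2), the five-membered transition ring being the only one within reach. C2 is controlled by the catalyst, whose phthalimido-tert-leucinate wall should let only one of the two enantiotopic benzylic hydrogens approach the carbene, and C3 is set cis to C2 in the same compact transition state, a relationship that step 7 corrects to trans under control of C2. The step needs site selectivity, secured because the reacting C–H bond is the only one five atoms from the carbene and is made hydridic by O1 and the electron-rich aryl ring (the methoxy, benzyloxy and propyl C–H bonds are out of reach), and enantioselectivity, which rests on the catalyst at low temperature with slow addition to suppress carbene dimerisation.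

**Step 7**
Reactants: 9 ethyl (2R,3S)-2-[4-(benzyloxy)-3-methoxyphenyl]-5-{3-[(tert-butyldimethylsilyl)oxy]propyl}-7-methoxy-2,3-dihydro-1-benzofuran-3-carboxylate (cis)
Product: 10 ethyl (2R,3R)-2-[4-(benzyloxy)-3-methoxyphenyl]-5-{3-[(tert-butyldimethylsilyl)oxy]propyl}-7-methoxy-2,3-dihydro-1-benzofuran-3-carboxylate (trans)
Conditions: NaOEt (0.3 equiv), EtOH/THF, 0 °C to rt
Reagents that add atoms: none
Why: Base-mediated epimerisation through the C3 ester enolate should equilibrate to the thermodynamically favoured trans isomer (aryl and ester on opposite faces), with the C3 configuration dictated by the untouched C2 centre and with ethoxide matching the ethyl ester.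

**Step 8**
Reactants: 10 ethyl (2R,3R)-2-[4-(benzyloxy)-3-methoxyphenyl]-5-{3-[(tert-butyldimethylsilyl)oxy]propyl}-7-methoxy-2,3-dihydro-1-benzofuran-3-carboxylate (trans)
Product: 11 [(2R,3S)-2-[4-(benzyloxy)-3-methoxyphenyl]-5-{3-[(tert-butyldimethylsilyl)oxy]propyl}-7-methoxy-2,3-dihydro-1-benzofuran-3-yl]methanol
Conditions: LiAlH4, THF, 0 °C; aqueous work-up
Reagents that add atoms: none
Why: Hydride reduction of the ester to the primary alcohol leaves the silyl and benzyl ethers intact and removes the acidic C3–H, so neither stereocentre can scramble afterwards (the descriptor at C3 changes only through CIP priorities).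

**Step 9**
Reactants: 11 [(2R,3S)-2-[4-(benzyloxy)-3-methoxyphenyl]-5-{3-[(tert-butyldimethylsilyl)oxy]propyl}-7-methoxy-2,3-dihydro-1-benzofuran-3-yl]methanol
Product: 12 4-[(2R,3S)-5-{3-[(tert-butyldimethylsilyl)oxy]propyl}-3-(hydroxymethyl)-7-methoxy-2,3-dihydro-1-benzofuran-2-yl]-2-methoxyphenol
Conditions: H2 (1 atm), 10% Pd/C, EtOAc, rt, monitored and stopped at full conversion
Reagents that add atoms: none
Why: Catalytic hydrogenolysis should cleave the unhindered acyclic aryl benzyl ether far faster than the ring C2–O1 bond, whose benzylic carbon is secondary and held in the ring, while the silyl ether is stable in neutral ethyl acetate.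

**Step 10**
Reactants: 12 4-[(2R,3S)-5-{3-[(tert-butyldimethylsilyl)oxy]propyl}-3-(hydroxymethyl)-7-methoxy-2,3-dihydro-1-benzofuran-2-yl]-2-methoxyphenol; 13 p-coumaric acid, (E)-3-(4-hydroxyphenyl)prop-2-enoic acid
Product: 14 [(2R,3S)-5-{3-[(tert-butyldimethylsilyl)oxy]propyl}-2-(4-hydroxy-3-methoxyphenyl)-7-methoxy-2,3-dihydro-1-benzofuran-3-yl]methyl (E)-3-(4-hydroxyphenyl)prop-2-enoate
Conditions: PPh3, DIAD, THF, 0 °C to rt
Reagents that add atoms: none
Why: Mitsunobu esterification activates the primary alcohol as an alkoxyphosphonium ion, which is displaced by the carboxylate, the only pronucleophile acidic enough to be engaged (pKa about 4.5 against about 10 for the two phenols), so no phenol protection is needed and the reacting CH2 carbon carries no stereocentre.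

**Step 11**
Reactants: 14 [(2R,3S)-5-{3-[(tert-butyldimethylsilyl)oxy]propyl}-2-(4-hydroxy-3-methoxyphenyl)-7-methoxy-2,3-dihydro-1-benzofuran-3-yl]methyl (E)-3-(4-hydroxyphenyl)prop-2-enoate
Product: 15 [(2R,3S)-2-(4-hydroxy-3-methoxyphenyl)-5-(3-hydroxypropyl)-7-methoxy-2,3-dihydro-1-benzofuran-3-yl]methyl (E)-3-(4-hydroxyphenyl)prop-2-enoate (target)
Conditions: HF·pyridine, pyridine/THF, 0 °C to rt
Reagents that add atoms: none
Why: Buffered fluoride desilylation should remove the primary silyl ether without touching the cinnamate ester, the E alkene or the C2–O1 benzylic ether.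

**Compound list**
1 | dihydroconiferyl alcohol, 4-(3-hydroxypropyl)-2-methoxyphenol | COc1cc(CCCO)ccc1O | starting material
2 | 4-(3-hydroxypropyl)-2-iodo-6-methoxyphenol | COc1cc(CCCO)cc(I)c1O | intermediate
3 | [4-(benzyloxy)-3-methoxyphenyl]methanol | COc1cc(CO)ccc1OCc1ccccc1 | starting material
4 | 1-(benzyloxy)-4-(chloromethyl)-2-methoxybenzene | COc1cc(CCl)ccc1OCc1ccccc1 | intermediate
5 | 3-(4-{[4-(benzyloxy)-3-methoxybenzyl]oxy}-3-iodo-5-methoxyphenyl)propan-1-ol | COc1cc(COc2c(I)cc(CCCO)cc2OC)ccc1OCc1ccccc1 | intermediate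
6 | tert-butyl[3-(4-{[4-(benzyloxy)-3-methoxybenzyl]oxy}-3-iodo-5-methoxyphenyl)propoxy]dimethylsilane | COc1cc(COc2c(I)cc(CCCO[Si](C)(C)C(C)(C)C)cc2OC)ccc1OCc1ccccc1 | intermediate
7 | ethyl diazoacetate | CCOC(=O)C=[N+]=[N-] | starting material
8 | ethyl 2-[2-{[4-(benzyloxy)-3-methoxybenzyl]oxy}-5-{3-[(tert-butyldimethylsilyl)oxy]propyl}-3-methoxyphenyl]-2-diazoacetate | CCOC(=O)C(=[N+]=[N-])c1cc(CCCO[Si](C)(C)C(C)(C)C)cc(OC)c1OCc1ccc(OCc2ccccc2)c(OC)c1 | intermediate
9 | ethyl (2R,3S)-2-[4-(benzyloxy)-3-methoxyphenyl]-5-{3-[(tert-butyldimethylsilyl)oxy]propyl}-7-methoxy-2,3-dihydro-1-benzofuran-3-carboxylate (cis) | COc1cc([C@@H]2Oc3c(OC)cc(CCCO[Si](C)(C)C(C)(C)C)cc3[C@@H]2C(=O)OCC)ccc1OCc1ccccc1 | intermediate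
10 | ethyl (2R,3R)-2-[4-(benzyloxy)-3-methoxyphenyl]-5-{3-[(tert-butyldimethylsilyl)oxy]propyl}-7-methoxy-2,3-dihydro-1-benzofuran-3-carboxylate (trans) | COc1cc([C@@H]2Oc3c(OC)cc(CCCO[Si](C)(C)C(C)(C)C)cc3[C@H]2C(=O)OCC)ccc1OCc1ccccc1 | intermediate
11 | [(2R,3S)-2-[4-(benzyloxy)-3-methoxyphenyl]-5-{3-[(tert-butyldimethylsilyl)oxy]propyl}-7-methoxy-2,3-dihydro-1-benzofuran-3-yl]methanol | COc1cc([C@@H]2Oc3c(OC)cc(CCCO[Si](C)(C)C(C)(C)C)cc3[C@H]2CO)ccc1OCc1ccccc1 | intermediate
12 | 4-[(2R,3S)-5-{3-[(tert-butyldimethylsilyl)oxy]propyl}-3-(hydroxymethyl)-7-methoxy-2,3-dihydro-1-benzofuran-2-yl]-2-methoxyphenol | COc1cc([C@@H]2Oc3c(OC)cc(CCCO[Si](C)(C)C(C)(C)C)cc3[C@H]2CO)ccc1O | intermediate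
13 | p-coumaric acid, (E)-3-(4-hydroxyphenyl)prop-2-enoic acid | O=C(O)/C=C/c1ccc(O)cc1 | starting material
14 | [(2R,3S)-5-{3-[(tert-butyldimethylsilyl)oxy]propyl}-2-(4-hydroxy-3-methoxyphenyl)-7-methoxy-2,3-dihydro-1-benzofuran-3-yl]methyl (E)-3-(4-hydroxyphenyl)prop-2-enoate | COc1cc([C@@H]2Oc3c(OC)cc(CCCO[Si](C)(C)C(C)(C)C)cc3[C@H]2COC(=O)/C=C/c2ccc(O)cc2)ccc1O | intermediate
15 | [(2R,3S)-2-(4-hydroxy-3-methoxyphenyl)-5-(3-hydroxypropyl)-7-methoxy-2,3-dihydro-1-benzofuran-3-yl]methyl (E)-3-(4-hydroxyphenyl)prop-2-enoate | COc1cc([C@@H]2Oc3c(OC)cc(CCCO)cc3[C@H]2COC(=O)/C=C/c2ccc(O)cc2)ccc1O | target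

**Total step count:** 11
**Longest linear sequence:** 10 steps (steps 1 and 3 to 11)

**Steps most likely to fail**

Step 6. The catalyst may discriminate poorly between the two enantiotopic benzylic C–H bonds, because the methoxy group flanking O1 changes the conformation of the benzyl ether, and the product would then be of low enantiomeric purity. The fallback gives up catalyst control and sets out from 8. Decomposition with achiral Rh2(OAc)4 in CH2Cl2 at rt should give, through the substrate-inherent cis preference of the insertion, the racemic cis ester F1. This is resolved by preparative chromatography on a polysaccharide-carbamate chiral stationary phase, and the (2R,3S) enantiomer is 9, where the route is rejoined.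

Step 5. Oxidative addition and C-palladation at the hindered, electron-rich ortho-alkoxy aryl iodide may be slower than loss of N2 from ethyl diazoacetate on palladium, so that carbene dimers form instead of the coupled diazo ester. The fallback builds the carbon skeleton first and introduces the diazo group afterwards, setting out from 6. Negishi-type α-arylation with the Reformatsky reagent BrZnCH2CO2Et (from ethyl bromoacetate and zinc), Pd2(dba)3 and XPhos in THF at 60 °C should give ethyl 2-[2-{[4-(benzyloxy)-3-methoxybenzyl]oxy}-5-{3-[(tert-butyldimethylsilyl)oxy]propyl}-3-methoxyphenyl]acetate F2. Regitz diazo transfer with 4-acetamidobenzenesulfonyl azide and DBU in MeCN then returns to 8.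

Step 10. The phenols may compete as nucleophiles for the activated alcohol (ether formation and oligomers), eroding the chemoselectivity of the esterification. The fallback forms the ester before any phenol is free and builds the cinnamate alkene last, setting out from 11. Acylation with 2-(diethoxyphosphoryl)acetic acid (EDC·HCl, DMAP, CH2Cl2) should give the phosphonoacetate [(2R,3S)-2-[4-(benzyloxy)-3-methoxyphenyl]-5-{3-[(tert-butyldimethylsilyl)oxy]propyl}-7-methoxy-2,3-dihydro-1-benzofuran-3-yl]methyl 2-(diethoxyphosphoryl)acetate F3. Hydrogenolysis (H2, Pd/C, EtOAc) gives the phenol [(2R,3S)-5-{3-[(tert-butyldimethylsilyl)oxy]propyl}-2-(4-hydroxy-3-methoxyphenyl)-7-methoxy-2,3-dihydro-1-benzofuran-3-yl]methyl 2-(diethoxyphosphoryl)acetate F4. Horner–Wadsworth–Emmons olefination with commercial 4-[(tert-butyldimethylsilyl)oxy]benzaldehyde (LiCl, iPr2NEt, MeCN) should give the E cinnamate [(2R,3S)-5-{3-[(tert-butyldimethylsilyl)oxy]propyl}-2-(4-hydroxy-3-methoxyphenyl)-7-methoxy-2,3-dihydro-1-benzofuran-3-yl]methyl (E)-3-{4-[(tert-butyldimethylsilyl)oxy]phenyl}prop-2-enoate F5. Desilylation of both silyl ethers with HF·pyridine then gives 15.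

**Further compounds**
F1 | step 6 | racemic cis ester, ethyl (2R,3S)- and (2S,3R)-2-[4-(benzyloxy)-3-methoxyphenyl]-5-{3-[(tert-butyldimethylsilyl)oxy]propyl}-7-methoxy-2,3-dihydro-1-benzofuran-3-carboxylate (both enantiomers shown) | COc1cc([C@@H]2Oc3c(OC)cc(CCCO[Si](C)(C)C(C)(C)C)cc3[C@@H]2C(=O)OCC)ccc1OCc1ccccc1.COc1cc([C@H]2Oc3c(OC)cc(CCCO[Si](C)(C)C(C)(C)C)cc3[C@H]2C(=O)OCC)ccc1OCc1ccccc1
F2 | step 5 | ethyl 2-[2-{[4-(benzyloxy)-3-methoxybenzyl]oxy}-5-{3-[(tert-butyldimethylsilyl)oxy]propyl}-3-methoxyphenyl]acetate | CCOC(=O)Cc1cc(CCCO[Si](C)(C)C(C)(C)C)cc(OC)c1OCc1ccc(OCc2ccccc2)c(OC)c1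
F3 | step 10 | [(2R,3S)-2-[4-(benzyloxy)-3-methoxyphenyl]-5-{3-[(tert-butyldimethylsilyl)oxy]propyl}-7-methoxy-2,3-dihydro-1-benzofuran-3-yl]methyl 2-(diethoxyphosphoryl)acetate | COc1cc([C@@H]2Oc3c(OC)cc(CCCO[Si](C)(C)C(C)(C)C)cc3[C@H]2COC(=O)CP(=O)(OCC)OCC)ccc1OCc1ccccc1
F4 | step 10 | [(2R,3S)-5-{3-[(tert-butyldimethylsilyl)oxy]propyl}-2-(4-hydroxy-3-methoxyphenyl)-7-methoxy-2,3-dihydro-1-benzofuran-3-yl]methyl 2-(diethoxyphosphoryl)acetate | COc1cc([C@@H]2Oc3c(OC)cc(CCCO[Si](C)(C)C(C)(C)C)cc3[C@H]2COC(=O)CP(=O)(OCC)OCC)ccc1O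
F5 | step 10 | [(2R,3S)-5-{3-[(tert-butyldimethylsilyl)oxy]propyl}-2-(4-hydroxy-3-methoxyphenyl)-7-methoxy-2,3-dihydro-1-benzofuran-3-yl]methyl (E)-3-{4-[(tert-butyldimethylsilyl)oxy]phenyl}prop-2-enoate | COc1cc([C@@H]2Oc3c(OC)cc(CCCO[Si](C)(C)C(C)(C)C)cc3[C@H]2COC(=O)/C=C/c2ccc(O[Si](C)(C)C(C)(C)C)cc2)ccc1O
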